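**Plan**

1. Retrosynthesis (rings: A benzene, B dihydropyran, C ten-membered carbocycle; chroman numbering O1, C2–C8a for rings A and B): ring C is cut at its endocyclic Z-alkene and exocyclic methylidene (enyne/ring-closing metathesis); ring B is cut at both of its bonds to ring A (C8a–O1 and C4a–C4); ring A loses its two formyl C–C bonds and two phenolic C–O bonds; two epoxide-opening C–C bonds lead back to geraniol.
2. Enabling feature: ring A carries oxygen on its three alternate carbons (C5, C7, C8a), so threefold-symmetric 1,3,5-trifluorobenzene can stand for it. Any of its C–H positions lies between two C–F bonds and gives the carbanion for the C4a–C4 bond, and the C–F next to it is displaced by the C2 tertiary alkoxide to give the O1–C8a bond.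
3. The two fluorines left over later direct lithiation/formylation at C6 and C8 and are then exchanged for OH once the formyl groups activate them.
4. Forward order: geraniol chain → β-hydroxy isobutyl ketone → ring B by annulation onto ring A → side-chain stereocentre → ring C by metathesis → CHO and OH groups on ring A.
5. Stereochemistry: C2/C3 from Sharpless epoxidation of the E-alkene plus SN2 opening with inversion; C4 from ionic hydrogenation trans to the C3 substituent; the CH–CMe2OH centre from Shi epoxidation plus SN2 opening by a vinyl copper reagent; the Z ring alkene from ring strain under reversible metathesis.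

Key step: step 6

Assumption: the silyl-protected bromobutyne used in step 2 is taken as a catalogue reagent (otherwise two steps from but-3-yn-1-ol).

**Route**

Step 1
Reactants: 1 geraniol
Product: 2 (2R,3R)-2,3-epoxygeraniol
Conditions: Ti(OiPr)4 (5 mol%), D-(−)-diethyl tartrate (7 mol%), t-BuOOH, 4 Å MS, CH2Cl2, −20 °C
Reagents that add atoms: tert-butyl hydroperoxide CC(C)(C)OO
Why: Sharpless asymmetric epoxidation of the allylic alcohol delivers oxygen to one face of the E-alkene only, which sets C2 of ring B (R) and the epoxide carbon that becomes C3, while the isolated trisubstituted alkene is left alone.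

Step 2
Reactants: 2 (2R,3R)-2,3-epoxygeraniol; 3 (4-bromobut-1-yn-1-yl)triisopropylsilane
Product: 5 (2S,3R)-3,7-dimethyl-2-[4-(triisopropylsilyl)but-3-yn-1-yl]oct-6-ene-1,3-diol, via silylbutynylmagnesium bromide 4 (not isolated)
Conditions: 3 (3 equiv), Mg, THF, 40 °C; then 2, CuI (10 mol%), THF, −30 → 0 °C; aq. NH4Cl
Reagents that add atoms: none
Why: Copper-catalysed Grignard opening of a 2,3-epoxy alcohol proceeds by SN2 attack at the epoxide CH carbon (the other carbon is fully substituted) with inversion, so the E geometry of 1 is translated into the (2S,3R) diol that corresponds to the trans fusion of rings B and C.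

Step 3
Reactants: 5 (2S,3R)-3,7-dimethyl-2-[4-(triisopropylsilyl)but-3-yn-1-yl]oct-6-ene-1,3-diol
Product: 6 (2R,3R)-3-hydroxy-3,7-dimethyl-2-[4-(triisopropylsilyl)but-3-yn-1-yl]oct-6-enal
Conditions: TEMPO (10 mol%), PhI(OAc)2 (1.1 equiv), CH2Cl2, rt
Reagents that add atoms: none
Why: Nitroxyl-catalysed oxidation with PhI(OAc)2 is selective for the primary alcohol, leaves the tertiary alcohol, alkene and alkyne untouched and is mild enough to avoid epimerisation of the α-stereocentre.

Step 4
Reactants: 6 (2R,3R)-3-hydroxy-3,7-dimethyl-2-[4-(triisopropylsilyl)but-3-yn-1-yl]oct-6-enal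
Product: 7 (5S,6R)-2,6,10-trimethyl-5-[4-(triisopropylsilyl)but-3-yn-1-yl]undec-9-ene-4,6-diol (both C4 epimers)
Conditions: i-BuMgBr (2.5 equiv), THF, −78 → −20 °C
Reagents that add atoms: isobutylmagnesium bromide CC(C)C[Mg]Br
Why: Grignard addition to the aldehyde (one equivalent is consumed by the hydroxyl) should give the secondary carbinol, whose configuration is irrelevant because it is oxidised in step 5.

Step 5
Reactants: 7 (5S,6R)-2,6,10-trimethyl-5-[4-(triisopropylsilyl)but-3-yn-1-yl]undec-9-ene-4,6-diol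
Product: 8 (5R,6R)-6-hydroxy-2,6,10-trimethyl-5-[4-(triisopropylsilyl)but-3-yn-1-yl]undec-9-en-4-one
Conditions: Dess–Martin periodinane, NaHCO3, CH2Cl2, 0 °C → rt
Reagents that add atoms: none
Why: Dess–Martin oxidation of the secondary alcohol under buffered conditions should give the β-hydroxy ketone without touching the tertiary alcohol or epimerising the α-centre.

Step 6
Reactants: 8 (5R,6R)-6-hydroxy-2,6,10-trimethyl-5-[4-(triisopropylsilyl)but-3-yn-1-yl]undec-9-en-4-one; 9 1,3,5-trifluorobenzene
Product: 12 (2R,3S)-5,7-difluoro-2-methyl-2-(4-methylpent-3-en-1-yl)-4-(2-methylpropyl)-3-[4-(triisopropylsilyl)but-3-yn-1-yl]chroman-4-ol (C4 epimers), via 2,4,6-trifluorophenyllithium 10 (not isolated), via aryl carbinol dialkoxide 11 (not isolated)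
Conditions: 9 (2.2 equiv), n-BuLi (2.1 equiv), THF, −78 °C; LaCl3·2LiCl (0.3 equiv), then 8, −78 → −30 °C; then DMPU, 65 °C
Reagents that add atoms: none
Why: Lithiation of 9 between two fluorines gives 10, which adds to the lithium-chelated ketone of 8 at low temperature (aryl–C4 bond) to give 11; on warming in DMPU the C2 tertiary alkoxide of 11 attacks the neighbouring ortho C–F carbon of ring A, forms a fluorine-stabilised Meisenheimer anion and expels fluoride (aryl–O1 bond). The closest known reaction types are the 1,2-addition of polyfluoroaryllithiums to β-hydroxy ketones and the intramolecular SNAr O-arylation of alkoxides on fluoroarenes, run here as one operation. Ring B closes in a 6-exo-trig fashion by addition–elimination at the aromatic carbon. The only new stereocentre is the C4 carbinol, formed under chelation control and removed again in step 9, while C2 and C3 are untouched because the ketone is consumed at −78 °C before retro-aldol cleavage or enolisation can set in. The step needs site selectivity on the arene and between the two alkoxides: the threefold symmetry of 9 makes all C–H positions and both ortho fluorines equivalent, and only the C2 alkoxide can reach an ortho carbon through a six-membered transition state, the benzylic alkoxide being limited to a four-membered one.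

Step 7
Reactants: 12 (2R,3S)-5,7-difluoro-2-methyl-2-(4-methylpent-3-en-1-yl)-4-(2-methylpropyl)-3-[4-(triisopropylsilyl)but-3-yn-1-yl]chroman-4-ol
Product: 13 (2R,3S)-2-{2-[(2R)-3,3-dimethyloxiran-2-yl]ethyl}-5,7-difluoro-2-methyl-4-(2-methylpropyl)-3-[4-(triisopropylsilyl)but-3-yn-1-yl]chroman-4-ol (C4 epimers)
Conditions: D-fructose-derived Shi ketone (0.3 equiv), Oxone (2KHSO5·KHSO4·K2SO4), K2CO3, Bu4NHSO4, MeCN/CH2(OMe)2/aq. Na2B4O7, 0 °C
Reagents that add atoms: Oxone (potassium peroxymonosulfate) [K+].[O-]S(=O)(=O)OO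
Why: Shi epoxidation, in which the dioxirane formed from the chiral ketone epoxidises the only alkene (an electron-rich trisubstituted one) under reagent control to the (R)-epoxide, and the buffered basic medium spares the acid-labile benzylic alcohol.

Step 8
Reactants: 13 (2R,3S)-2-{2-[(2R)-3,3-dimethyloxiran-2-yl]ethyl}-5,7-difluoro-2-methyl-4-(2-methylpropyl)-3-[4-(triisopropylsilyl)but-3-yn-1-yl]chroman-4-ol
Product: 14 (2R,3S)-5,7-difluoro-2-[(3R)-3-(2-hydroxypropan-2-yl)pent-4-en-1-yl]-2-methyl-4-(2-methylpropyl)-3-[4-(triisopropylsilyl)but-3-yn-1-yl]chroman-4-ol (C4 epimers)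
Conditions: CH2=CHMgBr (5 equiv), CuI (20 mol%), THF, −30 → 0 °C
Reagents that add atoms: vinylmagnesium bromide C=C[Mg]Br
Why: Copper-catalysed SN2 opening at the secondary epoxide carbon (the other is fully substituted) with inversion should install the vinyl group and free the tertiary alcohol, which sets the (R)-configured CH–CMe2OH centre.

Step 9
Reactants: 14 (2R,3S)-5,7-difluoro-2-[(3R)-3-(2-hydroxypropan-2-yl)pent-4-en-1-yl]-2-methyl-4-(2-methylpropyl)-3-[4-(triisopropylsilyl)but-3-yn-1-yl]chroman-4-ol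
Product: 15 (2R,3S,4R)-5,7-difluoro-2-[(3R)-3-(2-hydroxypropan-2-yl)pent-4-en-1-yl]-2-methyl-4-(2-methylpropyl)-3-[4-(triisopropylsilyl)but-3-yn-1-yl]chromane
Conditions: Et3SiH (5 equiv), CF3CO2H (5 equiv), CH2Cl2, −40 → −10 °C
Reagents that add atoms: none
Why: Ionic hydrogenation, in which acid ionises only the tertiary benzylic alcohol to a cation stabilised by the O1 lone pair, and Et3SiH should deliver hydride trans to the C3 side chain (the face also remote from the pseudo-axial C2 methyl) to give the 3,4-cis (4R) chroman.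

Step 10
Reactants: 15 (2R,3S,4R)-5,7-difluoro-2-[(3R)-3-(2-hydroxypropan-2-yl)pent-4-en-1-yl]-2-methyl-4-(2-methylpropyl)-3-[4-(triisopropylsilyl)but-3-yn-1-yl]chromane
Product: 16 (2R,3S,4R)-3-(but-3-yn-1-yl)-5,7-difluoro-2-[(3R)-3-(2-hydroxypropan-2-yl)pent-4-en-1-yl]-2-methyl-4-(2-methylpropyl)chromane
Conditions: Bu4NF (1.5 equiv), THF, 0 °C → rt
Reagents that add atoms: none
Why: Fluoride-induced protodesilylation of the alkynylsilane frees the terminal alkyne needed for metathesis.

Step 11
Reactants: 16 (2R,3S,4R)-3-(but-3-yn-1-yl)-5,7-difluoro-2-[(3R)-3-(2-hydroxypropan-2-yl)pent-4-en-1-yl]-2-methyl-4-(2-methylpropyl)chromane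
Product: 18 tricyclic difluoride (target skeleton with F at C5 and C7 and H at C6 and C8), via butadienyl intermediate 17 (not isolated)
Conditions: second-generation Grubbs catalyst RuCl2(=CHPh)(PCy3)(H2IMes) (10 mol%), ethene (1 atm), CH2Cl2, rt; then argon purge, toluene (1 mM), 80 °C, further catalyst (10 mol%)
Reagents that add atoms: ethene C=C
Why: Enyne cross-metathesis with ethene turns the alkyne into a 2-substituted buta-1,3-diene and ring-closing metathesis between its monosubstituted terminus and the vinyl group then closes ring C, the Z ring alkene being expected because E-cyclodecenes are far more strained and the reaction is reversible.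

Step 12
Reactants: 18 tricyclic difluoride
Product: 20 tricyclic 5,7-difluoro-6,8-dicarbaldehyde, via lithium hemiaminal alkoxide 19 (not isolated)
Conditions: lithium 2,2,6,6-tetramethylpiperidide (2.3 equiv), THF, −78 °C; DMF (1.1 equiv); lithium 2,2,6,6-tetramethylpiperidide (1.5 equiv), −78 °C; DMF (3 equiv); aq. citric acid
Reagents that add atoms: N,N-dimethylformamide CN(C)C=O
Why: Directed ortho-lithiation and formylation, in which the C6–H between two fluorines and then the C8–H between F and O1 are removed by the hindered amide at −78 °C (no LiF loss) and trapped with DMF, the first formyl group staying masked as its hemiaminal alkoxide during the second lithiation.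

Step 13
Reactants: 20 tricyclic 5,7-difluoro-6,8-dicarbaldehyde
Product: 22 CNP0479784.1 (target), via bis(silylethyl) ether 21 (not isolated)
Conditions: NaH (3 equiv), Me3SiCH2CH2OH (4 equiv), THF, 0 °C → rt; then Bu4NF (6 equiv), rt → 40 °C; aq. HCl work-up
Reagents that add atoms: 2-(trimethylsilyl)ethanol C[Si](C)(C)CCO
Why: Nucleophilic aromatic substitution by addition–elimination, in which each fluorine is ortho or para to both formyl groups so the alkoxide displaces both while the neutral silylethyl ethers keep ring A electrophilic, and fluoride then triggers β-elimination of ethene and Me3SiF to release the two phenols.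

**Compound list**

1 | geraniol, (2E)-3,7-dimethylocta-2,6-dien-1-ol | CC(C)=CCC/C(C)=C/CO | starting material
2 | (2R,3R)-2,3-epoxygeraniol, [(2R,3R)-3-methyl-3-(4-methylpent-3-en-1-yl)oxiran-2-yl]methanol | CC(C)=CCC[C@@]1(C)O[C@@H]1CO | intermediate
3 | (4-bromobut-1-yn-1-yl)triisopropylsilane | BrCCC#C[Si](C(C)C)(C(C)C)C(C)C | starting material
4 | [4-(triisopropylsilyl)but-3-yn-1-yl]magnesium bromide | Br[Mg]CCC#C[Si](C(C)C)(C(C)C)C(C)C | intermediate
5 | (2S,3R)-3,7-dimethyl-2-[4-(triisopropylsilyl)but-3-yn-1-yl]oct-6-ene-1,3-diol | CC(C)=CCC[C@@](C)(O)[C@@H](CCC#C[Si](C(C)C)(C(C)C)C(C)C)CO | intermediate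
6 | (2R,3R)-3-hydroxy-3,7-dimethyl-2-[4-(triisopropylsilyl)but-3-yn-1-yl]oct-6-enal | CC(C)=CCC[C@@](C)(O)[C@@H](CCC#C[Si](C(C)C)(C(C)C)C(C)C)C=O | intermediate
7 | (5S,6R)-2,6,10-trimethyl-5-[4-(triisopropylsilyl)but-3-yn-1-yl]undec-9-ene-4,6-diol (both C4 epimers) | CC(C)=CCC[C@@](C)(O)[C@@H](CCC#C[Si](C(C)C)(C(C)C)C(C)C)C(O)CC(C)C | intermediate
8 | (5R,6R)-6-hydroxy-2,6,10-trimethyl-5-[4-(triisopropylsilyl)but-3-yn-1-yl]undec-9-en-4-one | CC(C)=CCC[C@@](C)(O)[C@@H](CCC#C[Si](C(C)C)(C(C)C)C(C)C)C(=O)CC(C)C | intermediate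
9 | 1,3,5-trifluorobenzene | Fc1cc(F)cc(F)c1 | starting material
10 | 2,4,6-trifluorophenyllithium | [Li]c1c(F)cc(F)cc1F | intermediate
11 | dilithium dialkoxide of (5R,6R)-2,6,10-trimethyl-4-(2,4,6-trifluorophenyl)-5-[4-(triisopropylsilyl)but-3-yn-1-yl]undec-9-ene-4,6-diol (C4 epimers) | CC(C)=CCC[C@@](C)(O[Li])[C@@H](CCC#C[Si](C(C)C)(C(C)C)C(C)C)C(O[Li])(CC(C)C)c1c(F)cc(F)cc1F | intermediate
12 | (2R,3S)-5,7-difluoro-2-methyl-2-(4-methylpent-3-en-1-yl)-4-(2-methylpropyl)-3-[4-(triisopropylsilyl)but-3-yn-1-yl]chroman-4-ol (C4 epimers) | CC(C)=CCC[C@@]2(C)Oc3cc(F)cc(F)c3C(O)(CC(C)C)[C@@H]2CCC#C[Si](C(C)C)(C(C)C)C(C)C | intermediate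
13 | (2R,3S)-2-{2-[(2R)-3,3-dimethyloxiran-2-yl]ethyl}-5,7-difluoro-2-methyl-4-(2-methylpropyl)-3-[4-(triisopropylsilyl)but-3-yn-1-yl]chroman-4-ol (C4 epimers) | CC1(C)O[C@@H]1CC[C@@]2(C)Oc3cc(F)cc(F)c3C(O)(CC(C)C)[C@@H]2CCC#C[Si](C(C)C)(C(C)C)C(C)C | intermediate
14 | (2R,3S)-5,7-difluoro-2-[(3R)-3-(2-hydroxypropan-2-yl)pent-4-en-1-yl]-2-methyl-4-(2-methylpropyl)-3-[4-(triisopropylsilyl)but-3-yn-1-yl]chroman-4-ol (C4 epimers) | C=C[C@H](C(C)(C)O)CC[C@@]2(C)Oc3cc(F)cc(F)c3C(O)(CC(C)C)[C@@H]2CCC#C[Si](C(C)C)(C(C)C)C(C)C | intermediate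
15 | (2R,3S,4R)-5,7-difluoro-2-[(3R)-3-(2-hydroxypropan-2-yl)pent-4-en-1-yl]-2-methyl-4-(2-methylpropyl)-3-[4-(triisopropylsilyl)but-3-yn-1-yl]chromane | C=C[C@H](C(C)(C)O)CC[C@@]2(C)Oc3cc(F)cc(F)c3[C@H](CC(C)C)[C@@H]2CCC#C[Si](C(C)C)(C(C)C)C(C)C | intermediate
16 | (2R,3S,4R)-3-(but-3-yn-1-yl)-5,7-difluoro-2-[(3R)-3-(2-hydroxypropan-2-yl)pent-4-en-1-yl]-2-methyl-4-(2-methylpropyl)chromane | C=C[C@H](C(C)(C)O)CC[C@@]2(C)Oc3cc(F)cc(F)c3[C@H](CC(C)C)[C@@H]2CCC#C | intermediate
17 | (2R,3S,4R)-5,7-difluoro-2-[(3R)-3-(2-hydroxypropan-2-yl)pent-4-en-1-yl]-2-methyl-3-(3-methylidenepent-4-en-1-yl)-4-(2-methylpropyl)chromane | C=C[C@H](C(C)(C)O)CC[C@@]2(C)Oc3cc(F)cc(F)c3[C@H](CC(C)C)[C@@H]2CCC(=C)C=C | intermediate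
18 | tricyclic difluoride: target skeleton (rings A, B, C; Z ring alkene, exocyclic methylidene, CMe2OH) with F at C5 and C7 and H at C6 and C8; (2R,3S,4R) in ring B, (R) at the CH–CMe2OH carbon | C=C1/C=C\[C@H](C(C)(C)O)CC[C@@]2(C)Oc3cc(F)cc(F)c3[C@H](CC(C)C)[C@@H]2CC1 | intermediate
19 | dilithium salt of 18 carrying CH(OLi)NMe2 at C6 and OLi at the carbinol | C=C1/C=C\[C@H](C(C)(C)O[Li])CC[C@@]2(C)Oc3cc(F)c(C(O[Li])N(C)C)c(F)c3[C@H](CC(C)C)[C@@H]2CC1 | intermediate
20 | 5,7-difluoro-6,8-dicarbaldehyde of 18, configurations unchanged | C=C1/C=C\[C@H](C(C)(C)O)CC[C@@]2(C)Oc3c(C=O)c(F)c(C=O)c(F)c3[C@H](CC(C)C)[C@@H]2CC1 | intermediate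
21 | 5,7-bis[2-(trimethylsilyl)ethoxy]-6,8-dicarbaldehyde (both F of 20 replaced) | C=C1/C=C\[C@H](C(C)(C)O)CC[C@@]2(C)Oc3c(C=O)c(OCC[Si](C)(C)C)c(C=O)c(OCC[Si](C)(C)C)c3[C@H](CC(C)C)[C@@H]2CC1 | intermediate
22 | CNP0479784.1, the 5,7-dihydroxy-6,8-dicarbaldehyde; (2R,3S,4R) in ring B, (R) at the CH–CMe2OH carbon, Z ring alkene | C=C1/C=C\[C@H](C(C)(C)O)CC[C@@]2(C)Oc3c(C=O)c(O)c(C=O)c(O)c3[C@H](CC(C)C)[C@@H]2CC1 | target

**Step count and risks**

Total step count: 13. Longest linear sequence: 13 steps (1 → 22).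

Steps most likely to fail:

1. Step 11. The ring-closing stage may give oligomers by cross-metathesis, may close onto the 1,1-disubstituted diene carbon (nine-membered ring) or may give an E/Z mixture, because the ten-membered ring is strained.

2. Step 6. The hindered ketone may be enolised or the aldolate may cleave by retro-aldol reaction instead of undergoing 1,2-addition, and ring closure may stall with the lithium counter-ion. The fallback sets out from 6 and comes back at 12 and moves the aryl addition to the more electrophilic aldehyde. Addition of 10 to 6 at −78 °C should give the benzylic diol F1. NaH in DMF at 60 °C should close ring B by SNAr to the chroman-4-ol F2. Dess–Martin oxidation should give the chroman-4-one F3. Addition of i-BuMgBr in the presence of CeCl3 at −78 °C should give 12.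

3. Step 8. Magnesium halide may act as a Lewis acid and cause opening at the tertiary carbon, rearrangement of the epoxide to a carbonyl compound or halohydrin formation instead of SN2 attack at the secondary carbon. The fallback sets out from 13 and comes back at 14 and uses a salt-free two-carbon nucleophile. Lithium acetylide–ethylenediamine complex in DMSO should open the epoxide at the secondary carbon with inversion to give the ethynyl carbinol F1-independent compound F4. Semi-hydrogenation (H2, Pd/CaCO3 poisoned with Pb(OAc)2, quinoline) should give 14, the bulky triisopropylsilyl alkyne being expected to react far more slowly.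

**Further compounds**

F1 | step 6 | (2S,3R)-3,7-dimethyl-2-[4-(triisopropylsilyl)but-3-yn-1-yl]-1-(2,4,6-trifluorophenyl)oct-6-ene-1,3-diol (C1 epimers) | CC(C)=CCC[C@@](C)(O)[C@@H](CCC#C[Si](C(C)C)(C(C)C)C(C)C)C(O)c1c(F)cc(F)cc1F
F2 | step 6 | (2R,3S)-5,7-difluoro-2-methyl-2-(4-methylpent-3-en-1-yl)-3-[4-(triisopropylsilyl)but-3-yn-1-yl]chroman-4-ol (C4 epimers) | CC(C)=CCC[C@@]2(C)Oc3cc(F)cc(F)c3C(O)[C@@H]2CCC#C[Si](C(C)C)(C(C)C)C(C)C
F3 | step 6 | (2R,3R)-5,7-difluoro-2-methyl-2-(4-methylpent-3-en-1-yl)-3-[4-(triisopropylsilyl)but-3-yn-1-yl]chroman-4-one | CC(C)=CCC[C@@]2(C)Oc3cc(F)cc(F)c3C(=O)[C@@H]2CCC#C[Si](C(C)C)(C(C)C)C(C)C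
F4 | step 8 | (2R,3S)-2-[(3R)-3-ethynyl-4-hydroxy-4-methylpentyl]-5,7-difluoro-2-methyl-4-(2-methylpropyl)-3-[4-(triisopropylsilyl)but-3-yn-1-yl]chroman-4-ol (C4 epimers) | C#C[C@H](C(C)(C)O)CC[C@@]2(C)Oc3cc(F)cc(F)c3C(O)(CC(C)C)[C@@H]2CCC#C[Si](C(C)C)(C(C)C)C(C)C
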